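## Retrosynthetic overview

- **Feature:** ring D has oxygen at C2 and C4, hydrogen at C3, C5 and C6, and one carbon substituent (the stereocentre) at C1. It is therefore the dehydrogenated enol form of a 4-alkylcyclohexane-1,3-dione and need not be an arene while the stereocentre is set next to ring B.
- **Late disconnections:** the ring A–ring B stilbene C=C (Horner–Wadsworth–Emmons, last C–C bond). After retro-aromatisation, ring D C1–C6 and C3–C4 (Michael–Claisen annulation of a 4,5-diarylpentan-2-one with methyl acrylate).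
- **Early disconnections:** the stereocentre–ring B C5 bond (rhodium/(R)-BINAP 1,4-addition of a ring B boronic acid to an (E)-enone) and the enone C=C (Wittig reaction of the ring C arylacetaldehyde).
- **Ring order:** rings A, B and C are bought as arenes. Ring D is the only ring built: it is closed as the dione and aromatised one step later. All eight methyl ethers are cleaved in the final step.

Key step: step 4

Assumption: the sense of induction in step 3 follows the established behaviour of BINAP–rhodium catalysts with (E)-configured acyclic acceptors, where (R)-BINAP gives the S product when the priority order at the new centre is aryl > CH2C=O > alkyl > H.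

## Route

Step 1
Reactants: 1 2-(3,5-dimethoxyphenyl)acetaldehyde; 2 1-(triphenylphosphoranylidene)propan-2-one
Product: 3 (3E)-5-(3,5-dimethoxyphenyl)pent-3-en-2-one
Conditions: CH2Cl2, rt
Reagents that add atoms: none
Why: Wittig olefination with a carbonyl-stabilised ylide should give the (E)-enone, and the neutral, salt-free medium at room temperature keeps the doubly activated C5 methylene from moving the double bond towards ring C.

Step 2
Reactants: 4 methyl 5-bromo-2,4-dimethoxybenzoate
Product: 6 [2,4-dimethoxy-5-(methoxycarbonyl)phenyl]boronic acid, via pinacol boronate 5 (not isolated)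
Conditions: B2pin2, PdCl2(dppf) (3 mol %), KOAc, dioxane, 90 °C; filter, concentrate; then NaIO4, NH4OAc, acetone/H2O, rt
Reagents that add atoms: bis(pinacolato)diboron CC1(C)OB(OC1(C)C)B1OC(C)(C)C(C)(C)O1; water O
Why: Miyaura borylation with the weak base KOAc tolerates the methyl ester, and periodate cleavage of the released pinacol in buffered aqueous acetone drives hydrolysis of 5 to the free boronic acid, which can transmetalate to rhodium without added base.

Step 3
Reactants: 3 (3E)-5-(3,5-dimethoxyphenyl)pent-3-en-2-one; 6 [2,4-dimethoxy-5-(methoxycarbonyl)phenyl]boronic acid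
Product: 7 methyl 5-[(2S)-1-(3,5-dimethoxyphenyl)-4-oxopentan-2-yl]-2,4-dimethoxybenzoate
Conditions: preformed [Rh(OH)((R)-binap)]2 (1.5 mol %), 6 (1.5 equiv), dioxane/H2O 10:1, 35 °C
Reagents that add atoms: none
Why: In this Hayashi–Miyaura asymmetric 1,4-addition the aryl–rhodium species carrying (R)-BINAP binds the (E)-enone so that ring B is delivered to the si face of C4, which sets the S centre, and water protonates the oxa-π-allyl rhodium intermediate, while the base-free medium at 35 °C limits protodeboronation of the ortho-methoxy boronic acid and migration of the enone double bond.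

Step 4
Reactants: 7 methyl 5-[(2S)-1-(3,5-dimethoxyphenyl)-4-oxopentan-2-yl]-2,4-dimethoxybenzoate; 8 methyl acrylate
Product: 10 methyl 5-[(1S)-2-(3,5-dimethoxyphenyl)-1-(2,4-dioxocyclohexyl)ethyl]-2,4-dimethoxybenzoate (both epimers at cyclohexyl C1), via delta-keto ester 9 (not isolated)
Conditions: KOtBu (1.2 equiv), THF, 0 °C, 15 min; 8 (1.1 equiv) added slowly, 0 °C → rt; then 1 M HCl
Reagents that add atoms: none
Why: tert-Butoxide and the tert-butanol it forms interconvert the two enolates of 7, the internal enolate at the side-chain C3 methylene adds to 8 in a Michael reaction (ring D C1–C6 bond) to give 9, and after proton transfer the C5 methyl-side enolate of 9 attacks the aliphatic ester and expels methoxide (ring D C3–C4 bond). The closest known reaction type is the consecutive Michael–Claisen [3+3] annulation of alkyl methyl ketones with acrylates under KOtBu, which gives 4-substituted cyclohexane-1,3-diones. The ring closes in a 6-(enolendo)-exo-trig mode, a favoured mode for enolates, and immediate deprotonation of the acidic dione makes the sequence irreversible. The only new stereocentre, the ring carbon bonded to the S centre, forms without control, remains epimerisable and is erased in step 5, whereas the S centre is beta to the carbonyl, has no acidic hydrogen and is untouched. The step needs site selectivity for the hindered methylene over the methyl group; this rests on the thermodynamic preference for the internal enolate under reversible proton transfer and is helped by slow addition of only a slight excess of 8, which also suppresses a second addition. Between the two esters the substrate decides: the benzoate is deactivated by its ortho and para methoxy groups and sits meta to the side chain, out of reach of any enolate of the same molecule, and alkoxide exchange at it would be harmless because this ester is reduced in step 6.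

Step 5
Reactants: 10 methyl 5-[(1S)-2-(3,5-dimethoxyphenyl)-1-(2,4-dioxocyclohexyl)ethyl]-2,4-dimethoxybenzoate
Product: 11 methyl 5-[(1S)-1-(2,4-dimethoxyphenyl)-2-(3,5-dimethoxyphenyl)ethyl]-2,4-dimethoxybenzoate
Conditions: I2 (2 equiv), MeOH, reflux; aq Na2S2O3 work-up
Reagents that add atoms: methanol CO
Why: In this iodine–methanol oxidative aromatisation the HI formed in situ catalyses conversion of the dione into a 1,3-dimethoxycyclohexadiene, and iodination with loss of HI removes two hydrogens to give the resorcinol dimethyl ether; both epimers converge because the epimeric carbon becomes sp2, the S centre has no acidic hydrogen, and hydride-abstracting quinone oxidants, which would endanger the diarylmethine C–H, are avoided.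

Step 6
Reactants: 11 methyl 5-[(1S)-1-(2,4-dimethoxyphenyl)-2-(3,5-dimethoxyphenyl)ethyl]-2,4-dimethoxybenzoate
Product: 12 {5-[(1S)-1-(2,4-dimethoxyphenyl)-2-(3,5-dimethoxyphenyl)ethyl]-2,4-dimethoxyphenyl}methanol
Conditions: LiAlH4, THF, 0 °C; then H2O, aq NaOH
Reagents that add atoms: none
Why: Hydride reduction of an ester to the primary alcohol acts on the only carbonyl group left, since aryl methyl ethers and the benzylic stereocentre are inert to LiAlH4.

Step 7
Reactants: 12 {5-[(1S)-1-(2,4-dimethoxyphenyl)-2-(3,5-dimethoxyphenyl)ethyl]-2,4-dimethoxyphenyl}methanol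
Product: 13 5-[(1S)-1-(2,4-dimethoxyphenyl)-2-(3,5-dimethoxyphenyl)ethyl]-2,4-dimethoxybenzaldehyde
Conditions: activated MnO2 (excess), CH2Cl2, rt
Reagents that add atoms: none
Why: MnO2 oxidation of benzylic alcohols is fast for this electron-rich carbinol, stops at the aldehyde and leaves the diarylmethine C–H alone.

Step 8
Reactants: 13 5-[(1S)-1-(2,4-dimethoxyphenyl)-2-(3,5-dimethoxyphenyl)ethyl]-2,4-dimethoxybenzaldehyde; 14 diethyl (3,5-dimethoxybenzyl)phosphonate
Product: 15 1-[(1S)-1-(2,4-dimethoxyphenyl)-2-(3,5-dimethoxyphenyl)ethyl]-5-[(E)-2-(3,5-dimethoxyphenyl)ethenyl]-2,4-dimethoxybenzene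
Conditions: 14 (1.3 equiv), NaH, THF, 0 °C; then 13, 0 °C → rt
Reagents that add atoms: none
Why: Horner–Wadsworth–Emmons olefination with a benzylic phosphonate anion adds reversibly and eliminates through the less crowded adduct, which should give the (E)-stilbene, and the anion is too weak a base to deprotonate the diarylmethine.

Step 9
Reactants: 15 1-[(1S)-1-(2,4-dimethoxyphenyl)-2-(3,5-dimethoxyphenyl)ethyl]-5-[(E)-2-(3,5-dimethoxyphenyl)ethenyl]-2,4-dimethoxybenzene
Product: 16 4-[(1S)-1-(2,4-dihydroxyphenyl)-2-(3,5-dihydroxyphenyl)ethyl]-6-[(E)-2-(3,5-dihydroxyphenyl)ethenyl]benzene-1,3-diol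
Conditions: BBr3 (16 equiv), CH2Cl2 (dilute), −78 °C → 0 °C, dark, argon; then ice/H2O
Reagents that add atoms: none
Why: In BBr3 cleavage of aryl methyl ethers each ether oxygen is complexed, bromide attacks the methyl group and the aryl borates are hydrolysed on quenching; low temperature and high dilution protect the (E)-alkene, and the stereocentre carries no leaving group.

## Compound list

| No. | Name | SMILES | Role |
|---|---|---|---|
| 1 | 2-(3,5-dimethoxyphenyl)acetaldehyde | COc1cc(CC=O)cc(OC)c1 | starting material |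
| 2 | 1-(triphenylphosphoranylidene)propan-2-one | CC(=O)C=P(c1ccccc1)(c1ccccc1)c1ccccc1 | starting material |
| 3 | (3E)-5-(3,5-dimethoxyphenyl)pent-3-en-2-one | COc1cc(C/C=C/C(C)=O)cc(OC)c1 | intermediate |
| 4 | methyl 5-bromo-2,4-dimethoxybenzoate | COC(=O)c1cc(Br)c(OC)cc1OC | starting material |
| 5 | methyl 2,4-dimethoxy-5-(4,4,5,5-tetramethyl-1,3,2-dioxaborolan-2-yl)benzoate | COC(=O)c1cc(B2OC(C)(C)C(C)(C)O2)c(OC)cc1OC | intermediate |
| 6 | [2,4-dimethoxy-5-(methoxycarbonyl)phenyl]boronic acid | COC(=O)c1cc(B(O)O)c(OC)cc1OC | intermediate |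
| 7 | methyl 5-[(2S)-1-(3,5-dimethoxyphenyl)-4-oxopentan-2-yl]-2,4-dimethoxybenzoate | COC(=O)c1cc([C@@H](Cc2cc(OC)cc(OC)c2)CC(C)=O)c(OC)cc1OC | intermediate |
| 8 | methyl acrylate | C=CC(=O)OC | starting material |
| 9 | methyl 5-[(2S)-3-acetyl-1-(3,5-dimethoxyphenyl)-6-methoxy-6-oxohexan-2-yl]-2,4-dimethoxybenzoate (C3 epimers) | COC(=O)c1cc([C@@H](Cc2cc(OC)cc(OC)c2)C(CCC(=O)OC)C(C)=O)c(OC)cc1OC | intermediate |
| 10 | methyl 5-[(1S)-2-(3,5-dimethoxyphenyl)-1-(2,4-dioxocyclohexyl)ethyl]-2,4-dimethoxybenzoate (cyclohexyl C1 epimers) | COC(=O)c1cc([C@@H](Cc2cc(OC)cc(OC)c2)C2CCC(=O)CC2=O)c(OC)cc1OC | intermediate |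
| 11 | methyl 5-[(1S)-1-(2,4-dimethoxyphenyl)-2-(3,5-dimethoxyphenyl)ethyl]-2,4-dimethoxybenzoate | COC(=O)c1cc([C@@H](Cc2cc(OC)cc(OC)c2)c2ccc(OC)cc2OC)c(OC)cc1OC | intermediate |
| 12 | {5-[(1S)-1-(2,4-dimethoxyphenyl)-2-(3,5-dimethoxyphenyl)ethyl]-2,4-dimethoxyphenyl}methanol | OCc1cc([C@@H](Cc2cc(OC)cc(OC)c2)c2ccc(OC)cc2OC)c(OC)cc1OC | intermediate |
| 13 | 5-[(1S)-1-(2,4-dimethoxyphenyl)-2-(3,5-dimethoxyphenyl)ethyl]-2,4-dimethoxybenzaldehyde | O=Cc1cc([C@@H](Cc2cc(OC)cc(OC)c2)c2ccc(OC)cc2OC)c(OC)cc1OC | intermediate |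
| 14 | diethyl (3,5-dimethoxybenzyl)phosphonate | CCOP(=O)(OCC)Cc1cc(OC)cc(OC)c1 | starting material |
| 15 | 1-[(1S)-1-(2,4-dimethoxyphenyl)-2-(3,5-dimethoxyphenyl)ethyl]-5-[(E)-2-(3,5-dimethoxyphenyl)ethenyl]-2,4-dimethoxybenzene | COc1cc(OC)cc(/C=C/c2cc([C@@H](Cc3cc(OC)cc(OC)c3)c3ccc(OC)cc3OC)c(OC)cc2OC)c1 | intermediate |
| 16 | 4-[(1S)-1-(2,4-dihydroxyphenyl)-2-(3,5-dihydroxyphenyl)ethyl]-6-[(E)-2-(3,5-dihydroxyphenyl)ethenyl]benzene-1,3-diol | Oc1cc(O)cc(/C=C/c2cc([C@@H](Cc3cc(O)cc(O)c3)c3ccc(O)cc3O)c(O)cc2O)c1 | target |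

## Step count and risks

Total step count: 9.
Longest linear sequence: 8 (steps 2–9 from 4, or steps 1 and 3–9 from 1).

**Steps most likely to fail**

**1. Step 4.**
- What may go wrong: Michael addition through the less hindered methyl-side enolate, repeated addition of acrylate, or anionic oligomerisation of the acrylate.
- Fallback (sets out from 7, comes back at 10): the site of C–C bond formation is fixed before the acrylate is introduced. Ketone 7 is silylated under equilibrating conditions (TMSCl, NaI, Et3N, MeCN, rt), which favour the internal enol ether methyl 5-[(2S,3Z)-1-(3,5-dimethoxyphenyl)-4-(trimethylsilyloxy)pent-3-en-2-yl]-2,4-dimethoxybenzoate F1. Any terminal isomer is removed on deactivated silica. A Mukaiyama–Michael addition of F1 to 8 (TiCl4, CH2Cl2, −78 °C) should then give delta-keto ester 9, this time isolated. A separate Claisen cyclisation (KOtBu, THF, 0 °C, then 1 M HCl) closes 9 to 10.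

**2. Step 5.**
- What may go wrong: electrophilic iodination of ring C or of the newly formed ring D, incomplete enol etherification so that phenolic material persists, or sluggish dehydrogenation next to the bulky substituent.
- Fallback (sets out from 10, comes back at 11): dehydrogenation and O-methylation are separated, and no halogen or acid is used. Dione 10 is treated with TMSOTf and Et3N (CH2Cl2, 0 °C) to give the bis(silyl) dienol ether methyl 5-{(1S)-1-[2,4-bis(trimethylsilyloxy)cyclohexa-2,4-dien-1-yl]-2-(3,5-dimethoxyphenyl)ethyl}-2,4-dimethoxybenzoate F2 (double-bond isomers converge). A Saegusa–Ito oxidation with Pd(OAc)2 in MeCN at rt, followed by mild desilylation on work-up, should give the free resorcinol methyl 5-[(1S)-1-(2,4-dihydroxyphenyl)-2-(3,5-dimethoxyphenyl)ethyl]-2,4-dimethoxybenzoate F3. MeI and K2CO3 in acetone convert F3 into 11.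

**3. Step 9.**
- What may go wrong: protonation of the electron-rich stilbene by HBr followed by oligomerisation, incomplete cleavage at some of the eight ether sites, or erosion of configuration through ipso-protonation of ring B or ring D.
- Fallback (sets out from 13, comes back at 16): the Lewis acid is used before the alkene exists, and the last deprotection is done with fluoride.
  - Main chain: aldehyde 13 is demethylated with BBr3 (CH2Cl2, −78 °C → rt) to 5-[(1S)-1-(2,4-dihydroxyphenyl)-2-(3,5-dihydroxyphenyl)ethyl]-2,4-dihydroxybenzaldehyde F4. TBSCl and imidazole in DMF give its hexakis(tert-butyldimethylsilyl) ether F5.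
  - Ring A partner: commercial methyl 3,5-dihydroxybenzoate is silylated to methyl 3,5-bis(tert-butyldimethylsilyloxy)benzoate F6 and reduced with DIBAL-H to [3,5-bis(tert-butyldimethylsilyloxy)phenyl]methanol F7. An Appel reaction (CBr4, PPh3) gives 3,5-bis(tert-butyldimethylsilyloxy)benzyl bromide F8. Heating F8 with P(OEt)3 (Michaelis–Arbuzov reaction) gives diethyl [3,5-bis(tert-butyldimethylsilyloxy)benzyl]phosphonate F9.
  - Endgame: Horner–Wadsworth–Emmons olefination of F5 with F9 (NaHMDS, THF, −78 °C → rt) should give the octakis(tert-butyldimethylsilyl) ether of the target F10. Et3N·3HF in THF at 0 °C then frees 16 under nearly neutral conditions.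

## Further compounds

F1 | step 4 | methyl 5-[(2S,3Z)-1-(3,5-dimethoxyphenyl)-4-(trimethylsilyloxy)pent-3-en-2-yl]-2,4-dimethoxybenzoate | COC(=O)c1cc([C@@H](Cc2cc(OC)cc(OC)c2)/C=C(/C)O[Si](C)(C)C)c(OC)cc1OC
F2 | step 5 | methyl 5-{(1S)-1-[2,4-bis(trimethylsilyloxy)cyclohexa-2,4-dien-1-yl]-2-(3,5-dimethoxyphenyl)ethyl}-2,4-dimethoxybenzoate | COC(=O)c1cc([C@@H](Cc2cc(OC)cc(OC)c2)C2CC=C(O[Si](C)(C)C)C=C2O[Si](C)(C)C)c(OC)cc1OC
F3 | step 5 | methyl 5-[(1S)-1-(2,4-dihydroxyphenyl)-2-(3,5-dimethoxyphenyl)ethyl]-2,4-dimethoxybenzoate | COC(=O)c1cc([C@@H](Cc2cc(OC)cc(OC)c2)c2ccc(O)cc2O)c(OC)cc1OC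
F4 | step 9 | 5-[(1S)-1-(2,4-dihydroxyphenyl)-2-(3,5-dihydroxyphenyl)ethyl]-2,4-dihydroxybenzaldehyde | O=Cc1cc([C@@H](Cc2cc(O)cc(O)c2)c2ccc(O)cc2O)c(O)cc1O
F5 | step 9 | hexakis(tert-butyldimethylsilyl) ether of F4 | O=Cc1cc([C@@H](Cc2cc(O[Si](C)(C)C(C)(C)C)cc(O[Si](C)(C)C(C)(C)C)c2)c2ccc(O[Si](C)(C)C(C)(C)C)cc2O[Si](C)(C)C(C)(C)C)c(O[Si](C)(C)C(C)(C)C)cc1O[Si](C)(C)C(C)(C)C
F6 | step 9 | methyl 3,5-bis(tert-butyldimethylsilyloxy)benzoate | COC(=O)c1cc(O[Si](C)(C)C(C)(C)C)cc(O[Si](C)(C)C(C)(C)C)c1
F7 | step 9 | [3,5-bis(tert-butyldimethylsilyloxy)phenyl]methanol | OCc1cc(O[Si](C)(C)C(C)(C)C)cc(O[Si](C)(C)C(C)(C)C)c1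
F8 | step 9 | 3,5-bis(tert-butyldimethylsilyloxy)benzyl bromide | BrCc1cc(O[Si](C)(C)C(C)(C)C)cc(O[Si](C)(C)C(C)(C)C)c1
F9 | step 9 | diethyl [3,5-bis(tert-butyldimethylsilyloxy)benzyl]phosphonate | CCOP(=O)(OCC)Cc1cc(O[Si](C)(C)C(C)(C)C)cc(O[Si](C)(C)C(C)(C)C)c1
F10 | step 9 | octakis(tert-butyldimethylsilyl) ether of 16 | CC(C)(C)[Si](C)(C)Oc1cc(O[Si](C)(C)C(C)(C)C)cc(/C=C/c2cc([C@@H](Cc3cc(O[Si](C)(C)C(C)(C)C)cc(O[Si](C)(C)C(C)(C)C)c3)c3ccc(O[Si](C)(C)C(C)(C)C)cc3O[Si](C)(C)C(C)(C)C)c(O[Si](C)(C)C(C)(C)C)cc2O[Si](C)(C)C(C)(C)C)c1
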